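**Plan**

- Retrosynthesis: the N2–C3 and C1–C8a bonds are cut together, which removes acetonitrile and leaves the (R)-1-arylpropan-2-ol 18. Then follow the aryl–CH2 bond (aryllithium plus (R)-propylene oxide), the C7–C1' biaryl bond (Suzuki–Miyaura) and the phenolic naphthalene ring (anionic annulation of an ortho-methallyl benzamide).
- Forward: the oxygenated, methylated naphthalene ring is annulated first, brominated para to its methoxy group and borylated. The biaryl is joined to 2-bromo-3-methoxyphenol and both phenols are silylated. The one unhindered aryl CH is borylated/brominated and takes up the three-carbon chain. The nitrogen ring closes last and fluoride frees the phenols.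
- Stereochemistry: C3 comes from (R)-propylene oxide and is inverted to (S) in the key step, where the nitrile nitrogen displaces a secondary triflate (SN2).
- Enabling feature: in the benzene ring of the isoquinoline, C8a is ortho to the C8 methoxy group and para to the C6 oxygen, so it captures the nitrilium carbon readily. C4a, which holds the side chain, is meta to both oxygens, so aryl participation at C3 gains no help and the displacement should stay stereospecific. Acetonitrile supplies N2, C1 and the C1 methyl group.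

Key step: step 9

Assumption: the SMILES fixes only C3 as (S) and gives no descriptor for the C7–C1' biaryl axis, so the axis is left uncontrolled; where rotation is slow, compounds 12 to 23 are expected as atropisomer mixtures that all match the drawn structures.

**Route**

Step 1
Reactants: 1 N,N-diethyl-2-methoxybenzamide; 2 3-bromo-2-methylprop-1-ene
Product: 5 N,N-diethyl-2-methoxy-6-(2-methylprop-2-en-1-yl)benzamide, via aryllithium 3 (not isolated), via arylmagnesium bromide 4 (not isolated)
Conditions: s-BuLi, TMEDA, THF, −78 °C; MgBr2·OEt2, −78 °C to rt; then 2, rt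
Reagents that add atoms: none
Why: Directed ortho metalation, in which the diethylamide outranks the methoxy group as director so that lithiation should occur at C6, followed by transmetalation to the aryl Grignard reagent, which is allylated cleanly by the allylic bromide.

Step 2
Reactants: 5 ortho-methallyl benzamide
Product: 7 8-methoxy-3-methylnaphthalen-1-yl acetate, via lithium naphtholate 6 (not isolated)
Conditions: LiN(iPr)2, THF, −78 °C to rt; then Ac2O (excess), 0 °C
Reagents that add atoms: acetic anhydride CC(=O)OC(C)=O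
Why: Anionic ring annulation of an ortho-allyl benzamide, in which deprotonation of the benzylic/allylic CH2 gives a delocalised anion whose terminal carbon adds to the amide carbonyl (6-exo-trig); loss of diethylamide and enolisation should give the naphtholate, which is acetylated in the flask to mask the oxidation-prone naphthol.

Step 3
Reactants: 7 naphthyl acetate
Product: 8 5-bromo-8-methoxy-3-methylnaphthalen-1-yl acetate
Conditions: NBS, MeCN, 0 °C to rt, dark
Reagents that add atoms: N-bromosuccinimide O=C1CCC(=O)N1Br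
Why: Electrophilic aromatic bromination, in which the acetoxy group deactivates the methylated ring so that the methoxy group should direct bromine to the α-position para to it (C5).

Step 4
Reactants: 8 bromonaphthyl acetate
Product: 9 8-methoxy-3-methyl-5-(4,4,5,5-tetramethyl-1,3,2-dioxaborolan-2-yl)naphthalen-1-yl acetate
Conditions: B2pin2, PdCl2(dppf) (cat.), KOAc, 1,4-dioxane, 90 °C
Reagents that add atoms: bis(pinacolato)diboron CC1(C)OB(OC1(C)C)B1OC(C)(C)C(C)(C)O1
Why: Miyaura borylation of the aryl bromide under the weak base KOAc, which should leave the aryl acetate intact.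

Step 5
Reactants: 9 naphthylboronate; 10 2-bromo-3-methoxyphenol
Product: 12 5-(2-hydroxy-6-methoxyphenyl)-8-methoxy-3-methylnaphthalen-1-ol, via biaryl acetate 11 (not isolated)
Conditions: Pd(OAc)2 (cat.), SPhos, K3PO4, toluene/H2O, 90 °C; then NaOH, MeOH, rt; acidic work-up
Reagents that add atoms: none
Why: Suzuki–Miyaura coupling with a bulky dialkylbiarylphosphine, which suits the hindered 2,6-dioxygenated bromide and tolerates its free phenol, followed by saponification of the acetate so that both phenols are free for a single silylation.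

Step 6
Reactants: 12 biaryl diol
Product: 13 4-methoxy-1-[2-methoxy-6-(triisopropylsilyloxy)phenyl]-7-methyl-5-(triisopropylsilyloxy)naphthalene
Conditions: iPr3SiOTf, 2,6-lutidine, CH2Cl2, 0 °C to rt
Reagents that add atoms: triisopropylsilyl trifluoromethanesulfonate CC(C)[Si](OS(=O)(=O)C(F)(F)F)(C(C)C)C(C)C
Why: Silyl ether formation with the silyl triflate, which is reactive enough for the hindered ortho-aryl phenol and the peri-methoxy naphthol; the bulky silyl ether on the benzene ring is the steric control element for step 9.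

Step 7
Reactants: 13 bis(silyl ether)
Product: 15 1-[4-bromo-2-methoxy-6-(triisopropylsilyloxy)phenyl]-4-methoxy-7-methyl-5-(triisopropylsilyloxy)naphthalene, via arylboronate 14 (not isolated)
Conditions: [Ir(OMe)(cod)]2 (cat.), 4,4'-di-tert-butyl-2,2'-bipyridine, B2pin2, THF, 80 °C; evaporate; then CuBr2, MeOH/THF/H2O, 80 °C
Reagents that add atoms: copper dibromide [Cu+2].[Br-].[Br-]
Why: Iridium-catalysed aromatic C–H borylation under steric control followed by copper-mediated bromodeboronation in the same flask; the CH para to the naphthyl group is the only aromatic CH of 13 without an ortho or peri substituent, so bromine should enter meta to both ring oxygens, a position electrophilic bromination cannot reach.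

Step 8
Reactants: 15 aryl bromide; 16 (R)-2-methyloxirane
Product: 18 (2R)-1-{3-methoxy-4-[4-methoxy-7-methyl-5-(triisopropylsilyloxy)naphthalen-1-yl]-5-(triisopropylsilyloxy)phenyl}propan-2-ol, via aryllithium 17 (not isolated)
Conditions: n-BuLi, THF, −78 °C; then 16, BF3·OEt2, −78 °C; aq NH4Cl
Reagents that add atoms: none
Why: Bromine–lithium exchange followed by BF3-promoted SN2 opening of the epoxide at its CH2 carbon, which does not touch the stereocentre, so the (R) configuration of 16 is carried into 18.

Step 9
Reactants: 18 (R)-carbinol; 19 acetonitrile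
Product: 22 (3S)-8-methoxy-7-[4-methoxy-7-methyl-5-(triisopropylsilyloxy)naphthalen-1-yl]-1,3-dimethyl-6-(triisopropylsilyloxy)-3,4-dihydroisoquinoline, via secondary triflate 20 (not isolated), via nitrilium triflate 21 (not isolated)
Conditions: Tf2O, 2,6-di-tert-butyl-4-methylpyridine, MeCN/CH2Cl2, −40 °C to rt; aq NaHCO3
Reagents that add atoms: none
Why: Proposed new method: the alcohol is triflated at low temperature with retention, acetonitrile (the solvent) displaces the secondary triflate through nitrogen in an SN2 step to give the N-alkylnitrilium ion 21, and C8a then attacks the nitrilium carbon in an intramolecular electrophilic aromatic substitution, while the hindered pyridine only takes up the two equivalents of TfOH. The closest known reactions are the Ritter-type heteroannulation of 1-arylpropan-2-ols or allylarenes with nitriles in strong acid (a carbocation route to racemic 3-methyl-3,4-dihydroisoquinolines), the Tf2O-promoted Ritter amidation of alcohols, the N-alkylation of nitriles by alkyl triflates to nitrilium salts and the Tf2O-mediated Bischler–Napieralski closure through nitrilium ions; what is new is running the first bond as a stereospecific displacement so that one flask gives both bonds and the C3 configuration. The only ring closed is the six-membered N2–C1–C8a–C4a–C4–C3 ring, closed 6-endo-dig at the nitrilium carbon. No new stereocentre is created: C3 is inverted from (R) in 18 and 20 to (S) by backside attack, so its configuration is controlled by the substrate stereocentre that came from (R)-propylene oxide. The step needs (a) direct displacement in preference to ionisation, aryl participation or elimination, which the substrate should secure because C4a is meta to both ring oxygens (a phenonium ion or a benzylic cation gains nothing from them) and the base is too hindered for E2, and (b) closure ortho to the methoxy group and not ortho to the silyloxy group, which the bulk of the triisopropylsilyl group should secure, since both positions are electronically activated (each is ortho to one oxygen and para to the other).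

Step 10
Reactants: 22 bis(silyl) dihydroisoquinoline
Product: 23 (3S)-7-(5-hydroxy-4-methoxy-7-methylnaphthalen-1-yl)-8-methoxy-1,3-dimethyl-3,4-dihydroisoquinolin-6-ol
Conditions: Bu4NF, THF, 0 °C to rt; pH 7 buffer
Reagents that add atoms: none
Why: Fluoride-induced cleavage of both aryl silyl ethers, conditions that should leave the cyclic imine, the two methyl ethers and C3 untouched.

**Compound list**

1 | N,N-diethyl-2-methoxybenzamide | CCN(CC)C(=O)c1ccccc1OC | starting material
2 | 3-bromo-2-methylprop-1-ene (methallyl bromide) | C=C(C)CBr | starting material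
3 | N,N-diethyl-2-lithio-6-methoxybenzamide | CCN(CC)C(=O)c1c([Li])cccc1OC | intermediate
4 | [2-(diethylcarbamoyl)-3-methoxyphenyl]magnesium bromide | CCN(CC)C(=O)c1c([Mg]Br)cccc1OC | intermediate
5 | N,N-diethyl-2-methoxy-6-(2-methylprop-2-en-1-yl)benzamide | CCN(CC)C(=O)c1c(CC(C)=C)cccc1OC | intermediate
6 | lithium 8-methoxy-3-methylnaphthalen-1-olate | [Li+].[O-]c1cc(C)cc2cccc(OC)c12 | intermediate
7 | 8-methoxy-3-methylnaphthalen-1-yl acetate | CC(=O)Oc1cc(C)cc2cccc(OC)c12 | intermediate
8 | 5-bromo-8-methoxy-3-methylnaphthalen-1-yl acetate | CC(=O)Oc1cc(C)cc2c(Br)ccc(OC)c12 | intermediate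
9 | 8-methoxy-3-methyl-5-(4,4,5,5-tetramethyl-1,3,2-dioxaborolan-2-yl)naphthalen-1-yl acetate | CC(=O)Oc1cc(C)cc2c(B3OC(C)(C)C(C)(C)O3)ccc(OC)c12 | intermediate
10 | 2-bromo-3-methoxyphenol | COc1cccc(O)c1Br | starting material
11 | 5-(2-hydroxy-6-methoxyphenyl)-8-methoxy-3-methylnaphthalen-1-yl acetate | COc1cccc(O)c1-c1ccc(OC)c2c(OC(C)=O)cc(C)cc12 | intermediate
12 | 5-(2-hydroxy-6-methoxyphenyl)-8-methoxy-3-methylnaphthalen-1-ol | COc1cccc(O)c1-c1ccc(OC)c2c(O)cc(C)cc12 | intermediate
13 | 4-methoxy-1-[2-methoxy-6-(triisopropylsilyloxy)phenyl]-7-methyl-5-(triisopropylsilyloxy)naphthalene | COc1cccc(O[Si](C(C)C)(C(C)C)C(C)C)c1-c1ccc(OC)c2c(O[Si](C(C)C)(C(C)C)C(C)C)cc(C)cc12 | intermediate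
14 | 2-{3-methoxy-4-[4-methoxy-7-methyl-5-(triisopropylsilyloxy)naphthalen-1-yl]-5-(triisopropylsilyloxy)phenyl}-4,4,5,5-tetramethyl-1,3,2-dioxaborolane | COc1cc(B2OC(C)(C)C(C)(C)O2)cc(O[Si](C(C)C)(C(C)C)C(C)C)c1-c1ccc(OC)c2c(O[Si](C(C)C)(C(C)C)C(C)C)cc(C)cc12 | intermediate
15 | 1-[4-bromo-2-methoxy-6-(triisopropylsilyloxy)phenyl]-4-methoxy-7-methyl-5-(triisopropylsilyloxy)naphthalene | COc1cc(Br)cc(O[Si](C(C)C)(C(C)C)C(C)C)c1-c1ccc(OC)c2c(O[Si](C(C)C)(C(C)C)C(C)C)cc(C)cc12 | intermediate
16 | (R)-2-methyloxirane ((R)-propylene oxide) | C[C@@H]1CO1 | starting material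
17 | {3-methoxy-4-[4-methoxy-7-methyl-5-(triisopropylsilyloxy)naphthalen-1-yl]-5-(triisopropylsilyloxy)phenyl}lithium | COc1cc([Li])cc(O[Si](C(C)C)(C(C)C)C(C)C)c1-c1ccc(OC)c2c(O[Si](C(C)C)(C(C)C)C(C)C)cc(C)cc12 | intermediate
18 | (2R)-1-{3-methoxy-4-[4-methoxy-7-methyl-5-(triisopropylsilyloxy)naphthalen-1-yl]-5-(triisopropylsilyloxy)phenyl}propan-2-ol | C[C@@H](O)Cc1cc(OC)c(-c2ccc(OC)c3c(O[Si](C(C)C)(C(C)C)C(C)C)cc(C)cc23)c(O[Si](C(C)C)(C(C)C)C(C)C)c1 | intermediate
19 | acetonitrile | CC#N | starting material
20 | (2R)-1-{3-methoxy-4-[4-methoxy-7-methyl-5-(triisopropylsilyloxy)naphthalen-1-yl]-5-(triisopropylsilyloxy)phenyl}propan-2-yl trifluoromethanesulfonate | C[C@@H](OS(=O)(=O)C(F)(F)F)Cc1cc(OC)c(-c2ccc(OC)c3c(O[Si](C(C)C)(C(C)C)C(C)C)cc(C)cc23)c(O[Si](C(C)C)(C(C)C)C(C)C)c1 | intermediate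
21 | N-[(2S)-1-{3-methoxy-4-[4-methoxy-7-methyl-5-(triisopropylsilyloxy)naphthalen-1-yl]-5-(triisopropylsilyloxy)phenyl}propan-2-yl]acetonitrilium trifluoromethanesulfonate | C[C@H]([N+]#CC)Cc1cc(OC)c(-c2ccc(OC)c3c(O[Si](C(C)C)(C(C)C)C(C)C)cc(C)cc23)c(O[Si](C(C)C)(C(C)C)C(C)C)c1.[O-]S(=O)(=O)C(F)(F)F | intermediate
22 | (3S)-8-methoxy-7-[4-methoxy-7-methyl-5-(triisopropylsilyloxy)naphthalen-1-yl]-1,3-dimethyl-6-(triisopropylsilyloxy)-3,4-dihydroisoquinoline | COc1c2c(cc(O[Si](C(C)C)(C(C)C)C(C)C)c1-c1ccc(OC)c3c(O[Si](C(C)C)(C(C)C)C(C)C)cc(C)cc13)C[C@H](C)N=C2C | intermediate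
23 | (3S)-7-(5-hydroxy-4-methoxy-7-methylnaphthalen-1-yl)-8-methoxy-1,3-dimethyl-3,4-dihydroisoquinolin-6-ol | COc1c2c(cc(O)c1-c1ccc(OC)c3c(O)cc(C)cc13)C[C@H](C)N=C2C | target

**Count**

Total steps: 10. Longest linear sequence: 10 steps (1 to 23); compounds 2, 10, 16 and 19 enter as purchased partners.

**Steps most likely to fail**

Step 9 (Proposed new method). What may go wrong: ionisation of the triflate or aryl-assisted displacement competing with direct attack of the nitrile, which would erode the C3 configuration; loss of TfOH to the propenylarene; or ring closure ortho to the silyloxy group. The fallback uses known chemistry, sets out from 18 and comes back at 22. Mitsunobu azidation (PPh3, DIAD, (PhO)2P(O)N3, THF, 0 °C to rt) inverts C3 and should give 1-[(2S)-2-azidopropyl]-3-methoxy-4-[4-methoxy-7-methyl-5-(triisopropylsilyloxy)naphthalen-1-yl]-5-(triisopropylsilyloxy)benzene F1. Hydrogenation (H2, Pd/C, EtOAc, rt) should give the (2S)-propan-2-amine F2. Acetylation (Ac2O, Et3N, CH2Cl2) should give the (2S)-acetamide F3. Bischler–Napieralski cyclodehydration (Tf2O, 2-chloropyridine, CH2Cl2, −78 °C to rt) passes through the same nitrilium ion 21 and should give 22, with the silyl group steering the closure as in the main route.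

Step 7. What may go wrong: electrophilic bromination of the electron-rich naphthalene ring or loss of a silyl group during the copper-mediated bromodeboronation. The fallback avoids both the bromide and the organolithium of step 8; it sets out from 14 (isolated after the borylation half of step 7) and comes back at 18. Suzuki–Miyaura coupling with (E)-1-bromoprop-1-ene (PdCl2(dppf), K3PO4, THF/H2O, 60 °C) should give the (E)-propenylarene F4. Shi epoxidation with the D-fructose-derived ketone (KHSO5 as its triple salt with KHSO4 and K2SO4, K2CO3, MeCN/dimethoxymethane/buffer, 0 °C) should give the (2R,3R)-2-aryl-3-methyloxirane F5. Hydrogenolysis of the benzylic C–O bond (H2, Pd/C, EtOAc, rt) leaves the methyl-bearing carbinol centre untouched and should give (R)-alcohol 18.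

Step 5. What may go wrong: protodeboronation of the electron-rich naphthylboronate (faster once its acetate is cleaved) and slow oxidative addition to the hindered bromophenolate. The fallback reverses the polarity of the coupling in a Negishi reaction; it sets out from 10 and 8 and comes back at 13. Silylation of 10 (iPr3SiCl, imidazole, DMF) should give (2-bromo-3-methoxyphenoxy)triisopropylsilane F6. Bromine–lithium exchange (n-BuLi, THF, −78 °C) gives [2-methoxy-6-(triisopropylsilyloxy)phenyl]lithium F7, which is trapped at once with ZnCl2 as [2-methoxy-6-(triisopropylsilyloxy)phenyl]zinc chloride F8 before silyl migration can set in. Coupling of F8 with bromide 8 (Pd2(dba)3, SPhos, THF, 60 °C; the arylzinc tolerates the acetate) should give 8-methoxy-5-[2-methoxy-6-(triisopropylsilyloxy)phenyl]-3-methylnaphthalen-1-yl acetate F9. Methanolysis (K2CO3, MeOH, 0 °C) should give 8-methoxy-5-[2-methoxy-6-(triisopropylsilyloxy)phenyl]-3-methylnaphthalen-1-ol F10, and silylation (iPr3SiOTf, 2,6-lutidine, CH2Cl2) gives 13.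

Further compounds

F1 | step 9 | 1-[(2S)-2-azidopropyl]-3-methoxy-4-[4-methoxy-7-methyl-5-(triisopropylsilyloxy)naphthalen-1-yl]-5-(triisopropylsilyloxy)benzene | C[C@H](N=[N+]=[N-])Cc1cc(OC)c(-c2ccc(OC)c3c(O[Si](C(C)C)(C(C)C)C(C)C)cc(C)cc23)c(O[Si](C(C)C)(C(C)C)C(C)C)c1
F2 | step 9 | (2S)-1-{3-methoxy-4-[4-methoxy-7-methyl-5-(triisopropylsilyloxy)naphthalen-1-yl]-5-(triisopropylsilyloxy)phenyl}propan-2-amine | C[C@H](N)Cc1cc(OC)c(-c2ccc(OC)c3c(O[Si](C(C)C)(C(C)C)C(C)C)cc(C)cc23)c(O[Si](C(C)C)(C(C)C)C(C)C)c1
F3 | step 9 | N-[(2S)-1-{3-methoxy-4-[4-methoxy-7-methyl-5-(triisopropylsilyloxy)naphthalen-1-yl]-5-(triisopropylsilyloxy)phenyl}propan-2-yl]acetamide | C[C@H](NC(C)=O)Cc1cc(OC)c(-c2ccc(OC)c3c(O[Si](C(C)C)(C(C)C)C(C)C)cc(C)cc23)c(O[Si](C(C)C)(C(C)C)C(C)C)c1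
F4 | step 7 | 4-methoxy-1-{2-methoxy-4-[(E)-prop-1-en-1-yl]-6-(triisopropylsilyloxy)phenyl}-7-methyl-5-(triisopropylsilyloxy)naphthalene | C/C=C/c1cc(OC)c(-c2ccc(OC)c3c(O[Si](C(C)C)(C(C)C)C(C)C)cc(C)cc23)c(O[Si](C(C)C)(C(C)C)C(C)C)c1
F5 | step 7 | (2R,3R)-2-{3-methoxy-4-[4-methoxy-7-methyl-5-(triisopropylsilyloxy)naphthalen-1-yl]-5-(triisopropylsilyloxy)phenyl}-3-methyloxirane | C[C@H]1O[C@@H]1c1cc(OC)c(-c2ccc(OC)c3c(O[Si](C(C)C)(C(C)C)C(C)C)cc(C)cc23)c(O[Si](C(C)C)(C(C)C)C(C)C)c1
F6 | step 5 | (2-bromo-3-methoxyphenoxy)triisopropylsilane | COc1cccc(O[Si](C(C)C)(C(C)C)C(C)C)c1Br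
F7 | step 5 | [2-methoxy-6-(triisopropylsilyloxy)phenyl]lithium | COc1cccc(O[Si](C(C)C)(C(C)C)C(C)C)c1[Li]
F8 | step 5 | [2-methoxy-6-(triisopropylsilyloxy)phenyl]zinc chloride | COc1cccc(O[Si](C(C)C)(C(C)C)C(C)C)c1[Zn]Cl
F9 | step 5 | 8-methoxy-5-[2-methoxy-6-(triisopropylsilyloxy)phenyl]-3-methylnaphthalen-1-yl acetate | COc1cccc(O[Si](C(C)C)(C(C)C)C(C)C)c1-c1ccc(OC)c2c(OC(C)=O)cc(C)cc12
F10 | step 5 | 8-methoxy-5-[2-methoxy-6-(triisopropylsilyloxy)phenyl]-3-methylnaphthalen-1-ol | COc1cccc(O[Si](C(C)C)(C(C)C)C(C)C)c1-c1ccc(OC)c2c(O)cc(C)cc12
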